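The target is cut at the C4–C5 and O1–C5 bonds of the butenolide. Its Z enol lactone, O1–C5(=C6H–ring C), is the anti adduct of the C2 carboxylic acid across a C5≡C6 aryl alkyne held cis on the C3=C4 double bond. One palladium/copper operation therefore couples a ring C arylacetylene to a C4 vinyl iodide and closes the lactone 5-exo-dig, setting the C5=C6 geometry. The precursor is a (Z)-3-aryl-3-iodoacrylic acid carrying ring B at C4 and the (S)-carbinol with ring A at C3, itself assembled by an enantioselective iodo-aldol union of a ring B arylpropiolate with the ring A aldehyde.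

Key step: step 6

Labels: butenolide O1, C2 (carbonyl), C3, C4, C5, exocyclic C6; ring A = 3,5-dibromo-4-methoxyphenyl on the carbinol carbon, ring B = 3-bromo-4-hydroxyphenyl on C4, ring C = 3-bromo-4-hydroxyphenyl on C6.

Assumption: one enantiomer of the oxazaborolidinium ion from diphenylprolinol is taken to direct the nucleophile to the Re face of aldehyde 8, which gives the (S)-carbinol, by analogy with other additions in this catalyst class; that enantiomer is identified by a test reaction.

Step 1
Reactants: 1 3-bromo-4-hydroxybenzaldehyde; 2 dimethyl (1-diazo-2-oxopropyl)phosphonate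
Product: 3 2-bromo-4-ethynylphenol
Conditions: 2 (2 equiv), K2CO3 (3.5 equiv), MeOH, 0 °C → rt; aq. NH4Cl
Reagents that add atoms: none
Why: Seyferth–Gilbert homologation in its Ohira–Bestmann form, in which methoxide deacetylates 2 to the diazomethylphosphonate anion that olefinates the aldehyde and loses N2 to give the alkyne; no palladium or organolithium touches the aryl bromide, and the excess of reagent offsets the deactivation of the aldehyde by the para phenoxide.

Step 2
Reactants: 3 2-bromo-4-ethynylphenol
Product: 4 tert-butyl(2-bromo-4-ethynylphenoxy)dimethylsilane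
Conditions: TBSCl (1.2 equiv), imidazole (2.5 equiv), DMF, 0 °C → rt
Reagents that add atoms: tert-butyldimethylsilyl chloride, CC(C)(C)[Si](C)(C)Cl
Why: routine silylation of a phenol, which removes the acidic O–H before the amide-base step and gives the alkyne used twice (ring B in step 3, ring C in step 6).

Step 3
Reactants: 4 tert-butyl(2-bromo-4-ethynylphenoxy)dimethylsilane; 5 methyl chloroformate
Product: 7 methyl 3-[3-bromo-4-(tert-butyldimethylsilyloxy)phenyl]prop-2-ynoate, via lithium acetylide 6 (not isolated)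
Conditions: LiN(iPr)2 (1.05 equiv), THF, –78 °C; then ClCO2Me (1.5 equiv), –78 → 0 °C
Reagents that add atoms: none
Why: the amide base removes only the alkyne C–H, which is far more acidic than any aryl C–H (an alkyllithium would exchange the bromide), and C-acylation of the acetylide by a chloroformate is the standard ynoate synthesis.

Step 4
Reactants: 7 methyl 3-[3-bromo-4-(tert-butyldimethylsilyloxy)phenyl]prop-2-ynoate; 8 3,5-dibromo-4-methoxybenzaldehyde
Product: 11 methyl (2Z)-3-[3-bromo-4-(tert-butyldimethylsilyloxy)phenyl]-2-[(S)-(3,5-dibromo-4-methoxyphenyl)(hydroxy)methyl]-3-iodoprop-2-enoate, via silyl allenolate 9 (not isolated), via O-trimethylsilyl aldol adduct 10 (not isolated)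
Conditions: 7 (1.2 equiv), Me3SiI (1.3 equiv), tetrahydro-1-(2-methylphenyl)-3,3-diphenyl-1H,3H-pyrrolo[1,2-c][1,3,2]oxazaborole·HN(SO2CF3)2 (20 mol %, the enantiomer leading to the (S)-carbinol being chosen), CH2Cl2, –78 °C; then 1 M HCl, THF, 0 °C
Reagents that add atoms: iodotrimethylsilane, C[Si](C)(C)I
Why: Proposed new method: conjugate addition of iodide from Me3SiI to C4 of ynoate 7 should give the β-iodo silyl allenolate 9, whose C3 adds in a Mukaiyama-type aldol to aldehyde 8 held on the chiral boron cation, so the catalyst (one aldehyde face shielded by its aryl groups) sets the (S)-carbinol by Re-face attack, while approach of the aldehyde to the side of C3 remote from iodine, the same kinetic anti course seen in hydroiodination of arylpropiolates to (Z)-3-iodocinnamates, places iodine cis to the ester; silyl transfer gives 10 and dilute HCl frees the alcohol; the closest known reaction type is the oxazaborolidinium-catalysed three-component iodo-aldol of unsubstituted propiolates with aromatic aldehydes, and the β-aryl group, which slows iodide addition and crowds the allenolate, is the untested element.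

Step 5
Reactants: 11 methyl (2Z)-3-[3-bromo-4-(tert-butyldimethylsilyloxy)phenyl]-2-[(S)-(3,5-dibromo-4-methoxyphenyl)(hydroxy)methyl]-3-iodoprop-2-enoate
Product: 12 (2Z)-3-(3-bromo-4-hydroxyphenyl)-2-[(S)-(3,5-dibromo-4-methoxyphenyl)(hydroxy)methyl]-3-iodoprop-2-enoic acid
Conditions: LiOH·H2O (5 equiv), THF/H2O (3:1), 0 °C → rt; then 1 M HCl to pH 2–3
Reagents that add atoms: lithium hydroxide, [Li+].[OH-]
Why: saponification of a methyl ester with no α-hydrogen to epimerise, in which hydroxide also cleaves the labile aryl silyl ether; the carbinol C–O and C–C bonds are not touched, and the low temperature and the absence of an alcohol cosolvent limit addition–elimination at the iodine-bearing C4.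

Step 6
Reactants: 12 (2Z)-3-(3-bromo-4-hydroxyphenyl)-2-[(S)-(3,5-dibromo-4-methoxyphenyl)(hydroxy)methyl]-3-iodoprop-2-enoic acid; 4 tert-butyl(2-bromo-4-ethynylphenoxy)dimethylsilane
Product: 14 (5Z)-4-(3-bromo-4-hydroxyphenyl)-5-{[3-bromo-4-(tert-butyldimethylsilyloxy)phenyl]methylidene}-3-[(S)-(3,5-dibromo-4-methoxyphenyl)(hydroxy)methyl]furan-2(5H)-one, via enynoic acid 13 (not isolated)
Conditions: 4 (1.3 equiv), PdCl2(PPh3)2 (5 mol %), CuI (10 mol %), Et3N (5 equiv), degassed MeCN, rt
Reagents that add atoms: none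
Why: Zerovalent palladium formed from PdCl2(PPh3)2 should insert into the C4–I bond of 12, the copper acetylide of 4 transmetalates and reductive elimination forms the C4–C5 bond to give the (Z)-enynoic acid 13, whose carboxylate, held cis to the alkyne, then adds anti across C5≡C6 under activation by divalent palladium or monovalent copper before protodemetalation releases the enol lactone. The closest known reaction type is the tandem Sonogashira coupling and lactonisation of (Z)-3-iodoalk-2-enoic acids, 3-aryl ones included, with terminal alkynes to (Z)-5-ylidenebutenolides. The butenolide, the only ring made, closes by 5-exo-dig attack of O1 on C5. No stereocentre is created: the C5=C6 geometry follows from the anti oxymetalation, which leaves O1 and ring C cis (Z) and is also the less strained arrangement, and the (S)-carbinol is a spectator whose hydroxyl sits trans to the alkyne and cannot reach it. The step needs C–I over C–Br selectivity, secured by oxidative addition of the electron-poor vinyl iodide at room temperature long before any of the four oxygen-flanked aryl bromides, and 5-exo over 6-endo closure, favoured by the rigid cis placement of the carboxylate on the tetrasubstituted C3=C4 bond and by keeping ring C as its less donating silyl ether.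

Step 7
Reactants: 14 (5Z)-4-(3-bromo-4-hydroxyphenyl)-5-{[3-bromo-4-(tert-butyldimethylsilyloxy)phenyl]methylidene}-3-[(S)-(3,5-dibromo-4-methoxyphenyl)(hydroxy)methyl]furan-2(5H)-one
Product: 15 (5Z)-4-(3-bromo-4-hydroxyphenyl)-5-[(3-bromo-4-hydroxyphenyl)methylidene]-3-[(S)-(3,5-dibromo-4-methoxyphenyl)(hydroxy)methyl]furan-2(5H)-one
Conditions: Bu4NF (1.2 equiv), AcOH (1.5 equiv), THF, 0 °C
Reagents that add atoms: none
Why: fluoride cleaves the aryl silyl ether rapidly, and buffering with acetic acid keeps the medium too weakly basic to open the enol lactone or disturb the benzylic carbinol.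

Compound list
1 | 3-bromo-4-hydroxybenzaldehyde | O=Cc1ccc(O)c(Br)c1 | starting material
2 | dimethyl (1-diazo-2-oxopropyl)phosphonate | CC(=O)C(=[N+]=[N-])P(=O)(OC)OC | starting material
3 | 2-bromo-4-ethynylphenol | C#Cc1ccc(O)c(Br)c1 | intermediate
4 | tert-butyl(2-bromo-4-ethynylphenoxy)dimethylsilane | C#Cc1ccc(O[Si](C)(C)C(C)(C)C)c(Br)c1 | intermediate
5 | methyl chloroformate | COC(=O)Cl | starting material
6 | lithium {[3-bromo-4-(tert-butyldimethylsilyloxy)phenyl]ethynide} | [Li]C#Cc1ccc(O[Si](C)(C)C(C)(C)C)c(Br)c1 | intermediate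
7 | methyl 3-[3-bromo-4-(tert-butyldimethylsilyloxy)phenyl]prop-2-ynoate | COC(=O)C#Cc1ccc(O[Si](C)(C)C(C)(C)C)c(Br)c1 | intermediate
8 | 3,5-dibromo-4-methoxybenzaldehyde | COc1c(Br)cc(C=O)cc1Br | starting material
9 | 1-[3-bromo-4-(tert-butyldimethylsilyloxy)phenyl]-1-iodo-3-methoxy-3-(trimethylsilyloxy)propa-1,2-diene (allene axis racemic, lost in the next bond formation) | COC(O[Si](C)(C)C)=C=C(I)c1ccc(O[Si](C)(C)C(C)(C)C)c(Br)c1 | intermediate
10 | methyl (2Z)-3-[3-bromo-4-(tert-butyldimethylsilyloxy)phenyl]-2-[(S)-(3,5-dibromo-4-methoxyphenyl)(trimethylsilyloxy)methyl]-3-iodoprop-2-enoate | COc1c(Br)cc([C@H](O[Si](C)(C)C)/C(C(=O)OC)=C(/I)c2ccc(O[Si](C)(C)C(C)(C)C)c(Br)c2)cc1Br | intermediate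
11 | methyl (2Z)-3-[3-bromo-4-(tert-butyldimethylsilyloxy)phenyl]-2-[(S)-(3,5-dibromo-4-methoxyphenyl)(hydroxy)methyl]-3-iodoprop-2-enoate | COc1c(Br)cc([C@H](O)/C(C(=O)OC)=C(/I)c2ccc(O[Si](C)(C)C(C)(C)C)c(Br)c2)cc1Br | intermediate
12 | (2Z)-3-(3-bromo-4-hydroxyphenyl)-2-[(S)-(3,5-dibromo-4-methoxyphenyl)(hydroxy)methyl]-3-iodoprop-2-enoic acid | COc1c(Br)cc([C@H](O)/C(C(=O)O)=C(/I)c2ccc(O)c(Br)c2)cc1Br | intermediate
13 | (2Z)-3-(3-bromo-4-hydroxyphenyl)-5-[3-bromo-4-(tert-butyldimethylsilyloxy)phenyl]-2-[(S)-(3,5-dibromo-4-methoxyphenyl)(hydroxy)methyl]pent-2-en-4-ynoic acid | COc1c(Br)cc([C@H](O)/C(C(=O)O)=C(/C#Cc2ccc(O[Si](C)(C)C(C)(C)C)c(Br)c2)c2ccc(O)c(Br)c2)cc1Br | intermediate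
14 | (5Z)-4-(3-bromo-4-hydroxyphenyl)-5-{[3-bromo-4-(tert-butyldimethylsilyloxy)phenyl]methylidene}-3-[(S)-(3,5-dibromo-4-methoxyphenyl)(hydroxy)methyl]furan-2(5H)-one | COc1c(Br)cc([C@H](O)C2=C(c3ccc(O)c(Br)c3)/C(=C/c3ccc(O[Si](C)(C)C(C)(C)C)c(Br)c3)OC2=O)cc1Br | intermediate
15 | (5Z)-4-(3-bromo-4-hydroxyphenyl)-5-[(3-bromo-4-hydroxyphenyl)methylidene]-3-[(S)-(3,5-dibromo-4-methoxyphenyl)(hydroxy)methyl]furan-2(5H)-one (CID71459453) | COc1c(Br)cc([C@H](O)C2=C(c3ccc(O)c(Br)c3)/C(=C/c3ccc(O)c(Br)c3)OC2=O)cc1Br | target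

Total step count: 7.
Longest linear sequence: 7 steps (1 → 3 → 4 → 7 → 11 → 12 → 14 → 15); alkyne 4 enters a second time in step 6.

Steps most likely to fail

Step 4 (carries the label). The crowded β-aryl allenolate may add slowly, so that the chiral boron cation turns over poorly, the uncatalysed background pathway erodes facial selectivity, and warming to force conversion erodes the kinetic Z geometry. The fallback uses known chemistry and sets out from 7 and 8. The stoichiometric magnesium-mediated halo-aldol (MgI2, CH2Cl2, 0 °C), the established achiral form of this three-component reaction, would give the racemic methyl (2Z)-iodo hydroxy ester F1. Esterification of its carbinol with (S)-methoxy(phenyl)acetic acid (DCC, cat. DMAP, CH2Cl2) would give two diastereomers separable on silica, the (S)-carbinol (S)-methoxy(phenyl)acetate F2 and the (R)-carbinol (S)-methoxy(phenyl)acetate F3. F2 is then submitted to the LiOH conditions of step 5, which cleave the auxiliary ester, the methyl ester and the aryl silyl ether together, and the route is rejoined at 12.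

Step 6. After the coupling the carboxylate may add to C6 instead of C5 (6-endo closure to a pyranone), or ring closure may lag so that the enynoic acid accumulates and the alkyne is consumed by oxidative dimerisation. The fallback separates the two events and sets out from 11. Sonogashira coupling with 4 under the same PdCl2(PPh3)2/CuI/Et3N conditions at the ester stage, where no cyclisation can occur, would give the methyl enynoate with both phenols silylated F4. LiOH in THF/H2O would then give the enynoic acid with both phenols free F5. A catalytic silver salt (AgNO3 or Ag2CO3, acetone, rt), the known 5-exo-selective catalyst for (Z)-2-en-4-ynoic acids, would close the lactone and return to the route at 15.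

Step 5. Besides hydrolysing the hindered ester, hydroxide may deprotonate the carbinol, and the alkoxide can expel the ring A aldehyde by retro-aldol-type fragmentation with loss of iodide, the reverse of step 4. The fallback masks the carbinol and sets out from 11. Et3SiOTf and 2,6-lutidine (CH2Cl2, –78 °C) would give the carbinol triethylsilyl ether F6. LiOH would then give the silyl-protected iodo acid with ring B phenol free F7. Coupling–lactonisation with 4 as in step 6 would give the doubly silylated butenolide F8, and HF·pyridine (THF, 0 °C → rt) would remove both silyl groups and return to the route at 15.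

Further compounds
F1 | step 4 | racemic methyl (2Z)-3-[3-bromo-4-(tert-butyldimethylsilyloxy)phenyl]-2-[(3,5-dibromo-4-methoxyphenyl)(hydroxy)methyl]-3-iodoprop-2-enoate | COc1c(Br)cc(C(O)/C(C(=O)OC)=C(/I)c2ccc(O[Si](C)(C)C(C)(C)C)c(Br)c2)cc1Br
F2 | step 4 | methyl (2Z)-3-[3-bromo-4-(tert-butyldimethylsilyloxy)phenyl]-2-[(S)-(3,5-dibromo-4-methoxyphenyl){[(2S)-2-methoxy-2-phenylacetyl]oxy}methyl]-3-iodoprop-2-enoate | COc1c(Br)cc([C@H](OC(=O)[C@@H](OC)c2ccccc2)/C(C(=O)OC)=C(/I)c2ccc(O[Si](C)(C)C(C)(C)C)c(Br)c2)cc1Br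
F3 | step 4 | methyl (2Z)-3-[3-bromo-4-(tert-butyldimethylsilyloxy)phenyl]-2-[(R)-(3,5-dibromo-4-methoxyphenyl){[(2S)-2-methoxy-2-phenylacetyl]oxy}methyl]-3-iodoprop-2-enoate | COc1c(Br)cc([C@@H](OC(=O)[C@@H](OC)c2ccccc2)/C(C(=O)OC)=C(/I)c2ccc(O[Si](C)(C)C(C)(C)C)c(Br)c2)cc1Br
F4 | step 6 | methyl (2Z)-3,5-bis[3-bromo-4-(tert-butyldimethylsilyloxy)phenyl]-2-[(S)-(3,5-dibromo-4-methoxyphenyl)(hydroxy)methyl]pent-2-en-4-ynoate | COc1c(Br)cc([C@H](O)/C(C(=O)OC)=C(/C#Cc2ccc(O[Si](C)(C)C(C)(C)C)c(Br)c2)c2ccc(O[Si](C)(C)C(C)(C)C)c(Br)c2)cc1Br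
F5 | step 6 | (2Z)-3,5-bis(3-bromo-4-hydroxyphenyl)-2-[(S)-(3,5-dibromo-4-methoxyphenyl)(hydroxy)methyl]pent-2-en-4-ynoic acid | COc1c(Br)cc([C@H](O)/C(C(=O)O)=C(/C#Cc2ccc(O)c(Br)c2)c2ccc(O)c(Br)c2)cc1Br
F6 | step 5 | methyl (2Z)-3-[3-bromo-4-(tert-butyldimethylsilyloxy)phenyl]-2-[(S)-(3,5-dibromo-4-methoxyphenyl)(triethylsilyloxy)methyl]-3-iodoprop-2-enoate | COc1c(Br)cc([C@H](O[Si](CC)(CC)CC)/C(C(=O)OC)=C(/I)c2ccc(O[Si](C)(C)C(C)(C)C)c(Br)c2)cc1Br
F7 | step 5 | (2Z)-3-(3-bromo-4-hydroxyphenyl)-2-[(S)-(3,5-dibromo-4-methoxyphenyl)(triethylsilyloxy)methyl]-3-iodoprop-2-enoic acid | COc1c(Br)cc([C@H](O[Si](CC)(CC)CC)/C(C(=O)O)=C(/I)c2ccc(O)c(Br)c2)cc1Br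
F8 | step 5 | (5Z)-4-(3-bromo-4-hydroxyphenyl)-5-{[3-bromo-4-(tert-butyldimethylsilyloxy)phenyl]methylidene}-3-[(S)-(3,5-dibromo-4-methoxyphenyl)(triethylsilyloxy)methyl]furan-2(5H)-one | COc1c(Br)cc([C@H](O[Si](CC)(CC)CC)C2=C(c3ccc(O)c(Br)c3)/C(=C/c3ccc(O[Si](C)(C)C(C)(C)C)c(Br)c3)OC2=O)cc1Br
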